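The constants used here were chosen freely, and the outcome is calculated.

At the reading time of 80 s substrate is still reacting, so I count the fraction left, not the fraction made.

| flask | substrate | partner | temperature | time | remark |
|---|---|---|---|---|---|
| gamma | 0.20 M | 0.260 M | 80 °C | 80 s | everything together at the start |
| delta | 0.20 M (fed, over 50 s) | 0.260 M | 80 °C | 80 s | all else is in the flask from the start; the feed brings no volume worth counting |
| beta | 0.20 M | 0.260 M (fed, over 50 s) | 80 °C | 80 s | all else is in the flask from the start; the feed brings no volume worth counting |
| epsilon | 0.20 M | 0.260 M (fed, over 50 s) |  | 80 s | the addition at 40 °C, then warmed to 80 °C; the feed brings no volume worth counting |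

    intermediate A → intermediate B (k1 = 0.328 /s, Ea1 = 83.0 kJ/mol)
    target ⇌ isomer of the product (K2 = 1.4, k2 = 0.0251 /s, Ea2 = 87.0 kJ/mol, ΔH2 = −43.0 kJ/mol)
    partner + intermediate B → side product C (k3 = 0.0494 /M/s, Ea3 = 80.0 kJ/mol)
    substrate + partner → intermediate A (k4 = 0.0251 /M/s, Ea4 = 69.0 kJ/mol)
    substrate → side product A (k5 = 0.00385 /s, Ea5 = 89.0 kJ/mol)
    substrate → target (k6 = 0.00692 /s, Ea6 = 102 kJ/mol)
    partner + intermediate A → side product B (k7 = 0.00651 /M/s, Ea7 = 64.0 kJ/mol)
    (constants at 80 °C)

- all constants are for 80 °C and move with temperature by the activation energies and enthalpies

1. the flask with the highest amount of target, in percent of the substrate charged ("all alike" if they lie within 1.5 percentage points) (gamma / delta / beta / epsilon / all alike)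
2. final target, as a percentage of the substrate charged, in gamma
3. final target, as a percentage of the substrate charged, in delta
4. final target, as a percentage of the substrate charged, in beta
5. final target, as a percentage of the substrate charged, in epsilon

Substrate leaves by three channels, and the one through partner is pseudo-first-order while partner stands near its charge. With partner at its charge, the total loss constant is

s = 0.00692 /s + 0.00385 /s + 0.0251 /M/s × 0.260 M = 0.0173 /s

The target share S, the part of spent substrate that enters the pool of target plus isomer of the product, is 0.00692 /s over s, or 40.0%.

In gamma, the fraction left and the pool P are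

f = exp(−s t) = 25.1%, P = S(1 − f) = 30.0%

Target is a part of the pool, so on this reckoning, with partner held at its charge, the upper bound is 30.0%. With K = 1.4, isomer of the product over target at equilibrium, the equilibrium share P/(1 + K) gives the lower bound 12.5%.

To tighten this, I use the relaxation constant λ = 0.0251 /s × (1 + 1/K) = 0.0430 /s, which is faster than s. Target therefore runs ahead of its equilibrium share by f times a lag L, where τ is the hot time:

L = [K/(1 + K)] × 0.00692 /s/(λ − s) × [1 − exp(−(λ − s)τ)]

L = 0.137 for τ = 80 s, so in gamma P/(1 + K) + fL = 15.9%

For delta, I average the decay over the feed and keep the L of gamma as a rough figure. For beta, partner rises evenly, so its contact time is 55.0 s, and I keep the same L. For epsilon, I take the cold addition as idle and count 30.0 s of heat, both in f and in L.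

delta: f = 39.8%, P = 24.1%, target 15.5%

beta: f = 29.5%, P = 32.0%, target 17.4%

epsilon: f = 59.5%, P = 16.2%, L = 0.0844, target 11.8%

My highest flask is beta.

The forecast names beta, with 16.4% in gamma, 14.7% in delta, 18.6% in beta and 12% in epsilon, holding that “feeding partner keeps that drain low”; its gamma value lies inside my bracket, above my tightened line.

The simulation gives beta as highest, with 16.3% in gamma, 14.7% in delta, 18.1% in beta and 11.9% in epsilon.

In epsilon at 80.0 s, the step to target runs 1.2 times as fast as the step to intermediate A, which makes the momentary share 41.8%, higher than S, which I reckoned with partner at its charge. The relaxation half-life of target and isomer of the product by their own step alone, both ways together, at the later temperature of epsilon, is 16.1 s, shorter than the reading time.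

For epsilon read at 5.0 min, my fraction left, with partner held at its charge, is 1.32%, and S(1 − f)/(1 + K) gives 16.4%. That flask gives 17.7% of target, with substrate at 2.16% of its charge and partner at 55.4% of its own.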